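**Plan**

- Retrosynthetic cuts, in order: (a) the two O–benzyl bonds and the saturation of the A–B alkene (last step); (b) ring D itself at C1–C2 and C1–C6 of the salicylate (C1 = carboxyl-bearing carbon, C2 OH, C4 OMe, C6 side chain), back to a 2-pyranone plus an acetate unit; (c) the CH2–CH2 bond between ring C and ring D; (d) the A–B alkene; (e) the diaryl ether C–O bond.
- Enabling feature: ring D is a 6-alkyl-4-methoxysalicylate, so its C6/C5/C4(OMe)/C3/C2(OH) map onto C6/C5/C4(OMe)/C3/C2(=O) of 4-methoxy-6-methylpyran-2-one. The 6-methyl group of that heterocycle is acidic through the C5=C6–C3=C4–C2=O chain, so the benzylic C–C bond can be made before ring D exists, with OMe and OH already differentiated.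
- Forward order: rings A, B and C are bought as benzenes and joined (SNAr ether, HWE alkene); the ester becomes the benzylic bromide; the lithiated pyranone is alkylated; the pyranone is then converted into benzene ring D by ester-enolate opening at C2 and aldol re-closure; one hydrogenation finishes.
- Stereochemistry: the target has no stereocentre. The E-alkene from the HWE step and the cis enol-ether geometry of the open-chain intermediate are erased by hydrogenation and aromatisation.

Key step: step 6

**Route**

Step 1
Reactants: 1 3-hydroxy-5-methoxybenzaldehyde; 2 methyl 4-fluorobenzoate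
Product: 3 methyl 4-(3-formyl-5-methoxyphenoxy)benzoate
Conditions: K2CO3, DMSO, 120 °C
Reagents that add atoms: none
Why: Nucleophilic aromatic substitution (SNAr) of fluoride by the phenoxide should proceed because the para ester stabilises the Meisenheimer adduct, while the non-enolisable aldehyde is inert to carbonate.

Step 2
Reactants: 4 4-(benzyloxy)benzyl chloride
Product: 5 diethyl [4-(benzyloxy)benzyl]phosphonate
Conditions: P(OEt)3 (neat), 150 °C
Reagents that add atoms: triethyl phosphite, CCOP(OCC)OCC
Why: Michaelis–Arbuzov reaction of a reactive primary benzylic chloride, driven by loss of volatile chloroethane.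

Step 3
Reactants: 3 methyl 4-(3-formyl-5-methoxyphenoxy)benzoate; 5 diethyl [4-(benzyloxy)benzyl]phosphonate
Product: 7 methyl 4-{3-[(E)-2-(4-benzyloxyphenyl)ethenyl]-5-methoxyphenoxy}benzoate, via phosphonate carbanion 6 (not isolated)
Conditions: 5, KOtBu, THF, 0 °C; then 3, 0 °C → rt
Reagents that add atoms: none
Why: Horner–Wadsworth–Emmons olefination of the aryl aldehyde with a benzylic phosphonate carbanion should give the E-stilbene through reversible addition and syn elimination, the methyl ester being far less electrophilic than the aldehyde.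

Step 4
Reactants: 7 methyl 4-{3-[(E)-2-(4-benzyloxyphenyl)ethenyl]-5-methoxyphenoxy}benzoate
Product: 8 (4-{3-[(E)-2-(4-benzyloxyphenyl)ethenyl]-5-methoxyphenoxy}phenyl)methanol
Conditions: LiAlH4, THF, 0 °C; aqueous work-up
Reagents that add atoms: none
Why: Hydride reduction of the aryl ester to the primary benzylic alcohol; the unactivated stilbene, the diaryl ether and the benzyl ether are inert to LiAlH4.

Step 5
Reactants: 8 (4-{3-[(E)-2-(4-benzyloxyphenyl)ethenyl]-5-methoxyphenoxy}phenyl)methanol
Product: 9 1-{(E)-2-[4-(benzyloxy)phenyl]ethenyl}-3-[4-(bromomethyl)phenoxy]-5-methoxybenzene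
Conditions: CBr4, PPh3, CH2Cl2, 0 °C
Reagents that add atoms: carbon tetrabromide, BrC(Br)(Br)Br
Why: Appel reaction converts the primary benzylic alcohol to the bromide under neutral conditions that leave the electron-rich alkene and the ethers untouched.

Step 6
Reactants: 10 4-methoxy-6-methyl-2H-pyran-2-one; 9 1-{(E)-2-[4-(benzyloxy)phenyl]ethenyl}-3-[4-(bromomethyl)phenoxy]-5-methoxybenzene
Product: 12 6-[2-(4-{3-[(E)-2-(4-benzyloxyphenyl)ethenyl]-5-methoxyphenoxy}phenyl)ethyl]-4-methoxy-2H-pyran-2-one, via lithiated pyranone 11 (not isolated)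
Conditions: 10 (1.5 equiv), LDA (1.4 equiv), THF, −78 °C; then 9, DMPU, −78 → −30 °C
Reagents that add atoms: none
Why: LDA should remove a proton from the 6-methyl group of 10, giving anion 11 delocalised over C5, C3 and the lactone carbonyl oxygen, which displaces bromide from the primary benzylic carbon of 9 in an SN2 reaction through its exocyclic carbon. The closest known reaction type is the lateral (vinylogous) alkylation of 4-methoxy-6-methylpyran-2-one and of o-toluate esters with alkyl halides. No ring is closed and no stereocentre is formed. The step needs deprotonation at the methyl group rather than at C3–H, carbon alkylation at the exocyclic terminus rather than at C5, C3 or oxygen, and a single alkylation; the hindered amide base at −78 °C should give the delocalised lateral anion, attack through the exocyclic carbon is the only mode that restores the fully conjugated pyranone, and an excess of 11 over 9 with DMPU should keep substitution faster than proton exchange with product 12. Bromide 9 has no acidic C–H and no carbonyl group, and its unhindered benzylic carbon is activated by the para aryloxy group, so nothing in it should compete. The step attaches the complete A–B–C assembly to a skeleton that already carries the C4 methoxy group and the C2 oxygen of ring D in differentiated form.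

Step 7
Reactants: 12 6-[2-(4-{3-[(E)-2-(4-benzyloxyphenyl)ethenyl]-5-methoxyphenoxy}phenyl)ethyl]-4-methoxy-2H-pyran-2-one
Product: 14 benzyl 2-[2-(4-{3-[(E)-2-(4-benzyloxyphenyl)ethenyl]-5-methoxyphenoxy}phenyl)ethyl]-6-hydroxy-4-methoxybenzoate, via open-chain keto ester 13 (not isolated)
Conditions: BnOAc (3 equiv), LDA (3 equiv), THF, −78 °C; then 12, −78 → −20 °C; AcOH; then DBU, PhMe, 40 °C
Reagents that add atoms: benzyl acetate, CC(=O)OCc1ccccc1
Why: Proposed new method: the pyranone is a cyclic enol ester, so the ester enolate should add to the lactone carbonyl C2 and the adduct should open by loss of the C6 enolate to give keto ester 13, in which the C3 acyl group and the C6 methylene remain cis on the methoxy-bearing double bond as they were in the ring (or reach that geometry by easy rotation of the push–pull alkene); under DBU the doubly activated C2 methylene should then add to the freed C7 ketone (6-(enolendo)-exo-trig aldol), lose water and tautomerise to the phenol, the methyl enol ether blocking the lactonisation that competes in free triketo esters; the closest known reaction types are the Fujimoto–Belleau annulation of enol lactones with carbanions, the attack of benzylic carbanions on the lactone carbonyl of 4-methoxy-6-methylpyran-2-one with re-closure to naphthols, and the aldol aromatisation of 3,5,7-triketo esters to resorcylates.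

Step 8
Reactants: 14 benzyl 2-[2-(4-{3-[(E)-2-(4-benzyloxyphenyl)ethenyl]-5-methoxyphenoxy}phenyl)ethyl]-6-hydroxy-4-methoxybenzoate
Product: 15 2-hydroxy-6-[2-(4-{3-[2-(4-hydroxyphenyl)ethyl]-5-methoxyphenoxy}phenyl)ethyl]-4-methoxybenzoic acid
Conditions: H2 (1 atm), 10% Pd/C, EtOAc–MeOH, rt
Reagents that add atoms: none
Why: Heterogeneous catalytic hydrogenation should saturate the stilbene and hydrogenolyse both benzylic C–O bonds (aryl benzyl ether and benzyl ester) in one operation, under neutral conditions at room temperature that spare the diaryl ether, the methyl ethers and the decarboxylation-prone salicylic acid.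

**Compound list**

1 | 3-hydroxy-5-methoxybenzaldehyde | COc1cc(O)cc(C=O)c1 | starting material
2 | methyl 4-fluorobenzoate | COC(=O)c1ccc(F)cc1 | starting material
3 | methyl 4-(3-formyl-5-methoxyphenoxy)benzoate | COC(=O)c1ccc(Oc2cc(OC)cc(C=O)c2)cc1 | intermediate
4 | 4-(benzyloxy)benzyl chloride | ClCc1ccc(OCc2ccccc2)cc1 | starting material
5 | diethyl [4-(benzyloxy)benzyl]phosphonate | CCOP(=O)(Cc1ccc(OCc2ccccc2)cc1)OCC | intermediate
6 | potassium salt of the benzylic carbanion of 5 (phosphonate carbanion) | [K+].CCOP(=O)(OCC)[CH-]c1ccc(OCc2ccccc2)cc1 | intermediate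
7 | methyl 4-{3-[(E)-2-(4-benzyloxyphenyl)ethenyl]-5-methoxyphenoxy}benzoate | COC(=O)c1ccc(Oc2cc(OC)cc(/C=C/c3ccc(OCc4ccccc4)cc3)c2)cc1 | intermediate
8 | (4-{3-[(E)-2-(4-benzyloxyphenyl)ethenyl]-5-methoxyphenoxy}phenyl)methanol | OCc1ccc(Oc2cc(OC)cc(/C=C/c3ccc(OCc4ccccc4)cc3)c2)cc1 | intermediate
9 | 1-{(E)-2-[4-(benzyloxy)phenyl]ethenyl}-3-[4-(bromomethyl)phenoxy]-5-methoxybenzene | BrCc1ccc(Oc2cc(OC)cc(/C=C/c3ccc(OCc4ccccc4)cc3)c2)cc1 | intermediate
10 | 4-methoxy-6-methyl-2H-pyran-2-one | COC1=CC(=O)OC(C)=C1 | starting material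
11 | lithium salt of the 6-methyl anion of 10 (lithiated pyranone) | [Li+].[CH2-]C1=CC(OC)=CC(=O)O1 | intermediate
12 | 6-[2-(4-{3-[(E)-2-(4-benzyloxyphenyl)ethenyl]-5-methoxyphenoxy}phenyl)ethyl]-4-methoxy-2H-pyran-2-one | COC1=CC(=O)OC(CCc2ccc(Oc3cc(OC)cc(/C=C/c4ccc(OCc5ccccc5)cc4)c3)cc2)=C1 | intermediate
13 | benzyl (4E)-9-(4-{3-[(E)-2-(4-benzyloxyphenyl)ethenyl]-5-methoxyphenoxy}phenyl)-5-methoxy-3,7-dioxonon-4-enoate (open-chain keto ester) | O=C(OCc1ccccc1)CC(=O)/C=C(\CC(=O)CCc1ccc(Oc2cc(OC)cc(/C=C/c3ccc(OCc4ccccc4)cc3)c2)cc1)OC | intermediate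
14 | benzyl 2-[2-(4-{3-[(E)-2-(4-benzyloxyphenyl)ethenyl]-5-methoxyphenoxy}phenyl)ethyl]-6-hydroxy-4-methoxybenzoate | COc1cc(O)c(C(=O)OCc2ccccc2)c(CCc2ccc(Oc3cc(OC)cc(/C=C/c4ccc(OCc5ccccc5)cc4)c3)cc2)c1 | intermediate
15 | 2-hydroxy-6-[2-(4-{3-[2-(4-hydroxyphenyl)ethyl]-5-methoxyphenoxy}phenyl)ethyl]-4-methoxybenzoic acid | COc1cc(CCc2ccc(O)cc2)cc(Oc2ccc(CCc3cc(OC)cc(O)c3C(=O)O)cc2)c1 | target

**Step count and risks**

Total step count: 8. Longest linear sequence: 7 steps (steps 1, 3, 4, 5, 6, 7, 8); step 2 is a one-step side branch.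

Steps most likely to fail:

1. Step 7 (proposed new method). The ester enolate may take a proton from the side-chain methylene next to C6 instead of adding to the lactone carbonyl, or the opened keto ester may fail to re-close cleanly to the benzene. The fallback uses known chemistry, sets out from bromide 9 and comes back at 14. Commercial orsellinic acid (2,4-dihydroxy-6-methylbenzoic acid) would be converted with acetone, TFAA and TFA into 7-hydroxy-2,2,5-trimethyl-4H-1,3-benzodioxin-4-one F1, and O-methylated (MeI, K2CO3, acetone) to 7-methoxy-2,2,5-trimethyl-4H-1,3-benzodioxin-4-one F2. Lateral lithiation of F2 (LDA, THF, −78 °C) and alkylation with 9 should give 5-[2-(4-{3-[(E)-2-(4-benzyloxyphenyl)ethenyl]-5-methoxyphenoxy}phenyl)ethyl]-7-methoxy-2,2-dimethyl-4H-1,3-benzodioxin-4-one F3. Opening of the dioxinone with sodium benzyloxide (BnOH, NaH, THF) should deliver benzyl ester 14.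

2. Step 6 (key step). Metalation may occur at ring C3 instead of the methyl group, the lithiated pyranone may attack the lactone carbonyl of unreacted pyranone (self-condensation), a second alkylation may follow the first, or the activated bromide may decompose before it is consumed. The fallback replaces the alkylation by a carbonyl condensation, sets out from alcohol 8 and comes back at target 15. Oxidation of 8 (MnO2, CH2Cl2) should give 4-{3-[(E)-2-(4-benzyloxyphenyl)ethenyl]-5-methoxyphenoxy}benzaldehyde F4. Condensation of F4 with 10 (Mg(OMe)2, MeOH, reflux), the known route to 6-styryl-4-methoxypyranones, should give 6-[(E)-2-(4-{3-[(E)-2-(4-benzyloxyphenyl)ethenyl]-5-methoxyphenoxy}phenyl)ethenyl]-4-methoxy-2H-pyran-2-one F5. F5 has no acidic C–H next to C6; under the conditions of step 7 it should give benzyl 2-[(E)-2-(4-{3-[(E)-2-(4-benzyloxyphenyl)ethenyl]-5-methoxyphenoxy}phenyl)ethenyl]-6-hydroxy-4-methoxybenzoate F6. The hydrogenation of step 8 should then reduce both alkenes and remove both benzyl groups to give 15.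

3. Step 1. Substitution on the weakly activated fluoroarene may be slow, with hydrolysis of the methyl ester or degradation of the aldehyde at the temperature required. The fallback sets out from 1 and comes back at 3: Chan–Lam coupling of 1 with commercial 4-(methoxycarbonyl)phenylboronic acid (Cu(OAc)2, pyridine, 4 Å MS, CH2Cl2, air, rt) forms the same diaryl ether at room temperature and makes no new compound (F0).

**Further compounds**

F1 | step 7 | 7-hydroxy-2,2,5-trimethyl-4H-1,3-benzodioxin-4-one | CC1(C)OC(=O)c2c(C)cc(O)cc2O1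
F2 | step 7 | 7-methoxy-2,2,5-trimethyl-4H-1,3-benzodioxin-4-one | COc1cc(C)c2C(=O)OC(C)(C)Oc2c1
F3 | step 7 | 5-[2-(4-{3-[(E)-2-(4-benzyloxyphenyl)ethenyl]-5-methoxyphenoxy}phenyl)ethyl]-7-methoxy-2,2-dimethyl-4H-1,3-benzodioxin-4-one | COc1cc(CCc2ccc(Oc3cc(OC)cc(/C=C/c4ccc(OCc5ccccc5)cc4)c3)cc2)c2C(=O)OC(C)(C)Oc2c1
F4 | step 6 | 4-{3-[(E)-2-(4-benzyloxyphenyl)ethenyl]-5-methoxyphenoxy}benzaldehyde | O=Cc1ccc(Oc2cc(OC)cc(/C=C/c3ccc(OCc4ccccc4)cc3)c2)cc1
F5 | step 6 | 6-[(E)-2-(4-{3-[(E)-2-(4-benzyloxyphenyl)ethenyl]-5-methoxyphenoxy}phenyl)ethenyl]-4-methoxy-2H-pyran-2-one | COC1=CC(=O)OC(/C=C/c2ccc(Oc3cc(OC)cc(/C=C/c4ccc(OCc5ccccc5)cc4)c3)cc2)=C1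
F6 | step 6 | benzyl 2-[(E)-2-(4-{3-[(E)-2-(4-benzyloxyphenyl)ethenyl]-5-methoxyphenoxy}phenyl)ethenyl]-6-hydroxy-4-methoxybenzoate | COc1cc(O)c(C(=O)OCc2ccccc2)c(/C=C/c2ccc(Oc3cc(OC)cc(/C=C/c4ccc(OCc5ccccc5)cc4)c3)cc2)c1
F0 | step 1 | none | none
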